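Ring A (C10–C1–C2–C3–C4–C5) is unravelled to the cyclopentanone of commercial (S)-7a-methyl-tetrahydroindene-1,5-dione, whose quaternary carbon is already C5 in the correct absolute configuration. The key step is a Lewis-acid α-ketol (acyloin) rearrangement of a 1-acetylcyclopentan-1-ol: C5 migrates from C3 to C4. One operation thus enlarges the five-membered ring to ring A, makes C3 the ketone that later carries the tiglate, and inserts C4 with its C15 methyl next to quaternary C5. It exploits the C3(O)–C4(CH3)–C5(quaternary) array of ring A. Ring B is then completed by conjugate reduction, C9 oxygenation and C7 alkenylation.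

Key step: step 3

Remark (numbering): eremophilane locants are used throughout. Ring A = C1, C2, C3, C4, C5, C10; ring B = C5, C6, C7, C8, C9, C10; C14 = CH3 on C5, C15 = CH3 on C4; β is the face of C14. In the hydrindanes 1, 3 and 4 the five-ring carbonyl carbon is C3 and the ethylidene/acetyl carbon is C4.

Assumption: 1 is bought as its (S)-enantiomer (both enantiomers are commercial).

Step 1
Reactants: 1 (S)-7a-methyl-2,3,7,7a-tetrahydro-1H-indene-1,5(6H)-dione; 2 ethyltriphenylphosphonium bromide
Product: 3 (1Z,7aR)-1-ethylidene-7a-methyl-1,2,3,6,7,7a-hexahydro-5H-inden-5-one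
Conditions: KOt-Bu (2.4 equiv), 2 (2.5 equiv), THF, rt → 60 °C; aq. NH4Cl work-up
Reagents that add atoms: none
Why: Wittig olefination, in which the non-stabilised ylide should react only at the saturated five-ring ketone while excess base holds the enone as its dienolate (returned on work-up); the expected (Z)-geometry is of no consequence because C4 becomes a carbonyl carbon in step 2.

Step 2
Reactants: 3 (1Z,7aR)-1-ethylidene-7a-methyl-1,2,3,6,7,7a-hexahydro-5H-inden-5-one
Product: 4 (1R,7aS)-1-acetyl-1-hydroxy-7a-methyl-1,2,3,6,7,7a-hexahydro-5H-inden-5-one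
Conditions: RuCl3·xH2O (1 mol %), KHSO5 (as 2KHSO5·KHSO4·K2SO4), NaHCO3, EtOAc/MeCN/H2O, rt, short reaction time
Reagents that add atoms: potassium peroxymonosulfate KHSO5, OOS(=O)(=O)[O-].[K+]
Why: RuO4-catalysed ketohydroxylation of a trisubstituted alkene puts the hydroxyl on the fully substituted C3 and the ketone on C4; the electron-rich ethylidene should react well before the enone alkene, and attack anti to C14 sets the C3 hydroxyl α.

Step 3
Reactants: 4 (1R,7aS)-1-acetyl-1-hydroxy-7a-methyl-1,2,3,6,7,7a-hexahydro-5H-inden-5-one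
Product: 5 (4S,5S)-4α-hydroxy-4β,5β-dimethyl-Δ9(10)-octalin-3,8-dione
Conditions: BF3·OEt2 (0.3 equiv), CH2Cl2, 0 °C → rt
Reagents that add atoms: none
Why: α-Ketol (acyloin) rearrangement: BF3 chelates the hydroxyl and acetyl oxygens of 4, the C3–C5 bond migrates from the carbinol carbon C3 to the acetyl carbon C4 and C3 becomes the ring ketone, so the cyclopentane C3–C2–C1–C10–C5 becomes six-membered ring A with C4 inserted between C3 and C5. The closest known reaction type is the Lewis-acid D-homoannulation of 17-hydroxy-20-oxo steroids, which runs on the same hydrindane array. No ring is closed between chain ends: ring A arises by a suprafacial 1,2-alkyl shift (ring expansion by one carbon) with retention at the migrating quaternary C5. The new carbinol centre C4 is set by the syn-chelated transition state (C5 attacks the acetyl carbon from its own side, giving hydroxyl α and methyl β), and this centre is erased again in step 4. The step needs migration of C5 and not of C2: under Lewis-acid, cation-like conditions the more substituted quaternary carbon should migrate, and relief of five-ring strain together with formation of the ring ketone should drive the equilibrium to 5.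

Step 4
Reactants: 5 (4S,5S)-4α-hydroxy-4β,5β-dimethyl-Δ9(10)-octalin-3,8-dione
Product: 6 (4R,5R)-4β,5β-dimethyl-Δ9(10)-octalin-3,8-dione
Conditions: SmI2 (2.5 equiv), THF/MeOH, −78 °C; pH 7 buffer work-up
Reagents that add atoms: none
Why: SmI2 reductive cleavage of an α-hydroxy ketone: the C3 ketone with its axial α-hydroxyl should be reduced well before the enone, hydroxide leaves to give the C3=C4 samarium enolate, and methanol protonates C4 from the α face, anti to the axial C14 on neighbouring C5, which sets C15 β.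

Step 5
Reactants: 6 (4R,5R)-4β,5β-dimethyl-Δ9(10)-octalin-3,8-dione
Product: 7 (3S,4R,5R)-3β-hydroxy-4β,5β-dimethyl-Δ9(10)-octalin-8-one
Conditions: LiBH(s-Bu)3 (1.05 equiv), THF, −78 °C; aq. NH4Cl work-up
Reagents that add atoms: none
Why: Bulky borohydride reduction of the saturated C3 ketone (faster than the β,β-disubstituted enone): hydride should enter from the equatorial α side because the axial C14 blocks the β face, giving the axial 3β-alcohol.

Step 6
Reactants: 7 (3S,4R,5R)-3β-hydroxy-4β,5β-dimethyl-Δ9(10)-octalin-8-one; 8 tiglic acid, (E)-2-methylbut-2-enoic acid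
Product: 9 (3R,4R,5R)-3α-tigloyloxy-4β,5β-dimethyl-Δ9(10)-octalin-8-one
Conditions: PPh3, DIAD, 8, toluene, 0 °C → rt
Reagents that add atoms: none
Why: Mitsunobu esterification: SN2 displacement of the activated axial 3β-oxygen by tiglate inverts C3 and gives the equatorial 3α-ester directly, without touching the (E)-alkene of the acid.

Step 7
Reactants: 9 (3R,4R,5R)-3α-tigloyloxy-4β,5β-dimethyl-Δ9(10)-octalin-8-one
Product: 10 3α-tigloyloxy-8-(triethylsilyloxy)-4β,5β-dimethyl-10βH-Δ8(9)-octalin (cis-fused)
Conditions: [(Ph3P)CuH]6 (0.25 equiv), Et3SiCl, toluene, rt; filtration under argon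
Reagents that add atoms: chlorotriethylsilane, CC[Si](Cl)(CC)CC
Why: Copper hydride conjugate reduction with silyl trapping of the enolate (reductive silylation): hydride should add to C10 syn to the angular C14, as cuprates do with angularly methylated octalones, giving the cis-fused ring junction (10β-H) and the regiodefined C8=C9 enol ether, while the less electrophilic α,β-disubstituted tiglate should stay intact.

Step 8
Reactants: 10 3α-tigloyloxy-8-(triethylsilyloxy)-4β,5β-dimethyl-10βH-Δ8(9)-octalin
Product: 12 (3R,4R,5R,9R,10S)-3α-tigloyloxy-9β-hydroxy-4β,5β-dimethyl-10βH-decalin-8-one, via 9β-triethylsilyloxy ketone 11 (not isolated)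
Conditions: m-CPBA (1.05 equiv), NaHCO3, CH2Cl2, −20 °C; then aq. citric acid/THF, rt
Reagents that add atoms: m-chloroperbenzoic acid, O=C(OO)c1cccc(Cl)c1
Why: Rubottom oxidation: the peracid should epoxidise the electron-rich enol ether from the convex β face (ring A screens the α face, the tiglate alkene is electron-poor), silyl migration gives the 9β-silyloxy ketone and mild acid frees the equatorial 9β-alcohol.

Step 9
Reactants: 12 3α-tigloyloxy-9β-hydroxy-4β,5β-dimethyl-10βH-decalin-8-one; 13 3-methylbut-2-enoic acid (senecioic acid)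
Product: 14 (3R,4R,5R,9R,10S)-3α-tigloyloxy-9β-senecioyloxy-4β,5β-dimethyl-10βH-decalin-8-one
Conditions: DCC, DMAP (cat.), CH2Cl2, 0 °C → rt
Reagents that add atoms: none
Why: Steglich esterification acylates the secondary 9β-alcohol with retention, and no base strong enough to move the senecioate double bond out of conjugation is present.

Step 10
Reactants: 14 3α-tigloyloxy-9β-senecioyloxy-4β,5β-dimethyl-10βH-decalin-8-one; 15 2-bromopropene
Product: 18 (3R,4R,5R,7R,9R,10S)-3α-tigloyloxy-9β-senecioyloxy-10βH-eremophil-11-en-8-one (target), via lithium enolate 16 (not isolated), via zinc enolate 17 (not isolated)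
Conditions: LiN(SiMe3)2 (1.05 equiv), THF, −78 °C; ZnCl2 (1.1 equiv), −78 → 0 °C; 15, Pd[P(t-Bu)3]2 (5 mol %), THF, rt; aq. NH4Cl work-up
Reagents that add atoms: none
Why: Palladium-catalysed α-alkenylation of a ketone enolate (Negishi-type coupling of the zinc enolate): the amide base should deprotonate the C7 methylene and not the hindered, acyloxy-bearing C9 methine, the weakly basic zinc enolate should not deprotonate the product, and C–C bond formation on the convex β face places the isopropenyl group equatorial (7β) without double-bond migration into conjugation.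

Compound list
1 | (S)-7a-methyl-2,3,7,7a-tetrahydro-1H-indene-1,5(6H)-dione | C[C@]12CCC(=O)C=C1CCC2=O | starting material
2 | ethyltriphenylphosphonium bromide | CC[P+](c1ccccc1)(c1ccccc1)c1ccccc1.[Br-] | starting material
3 | (1Z,7aR)-1-ethylidene-7a-methyl-1,2,3,6,7,7a-hexahydro-5H-inden-5-one (angular methyl β, ethylidene methyl syn to C5) | C/C=C1/CCC2=CC(=O)CC[C@]12C | intermediate
4 | (1R,7aS)-1-acetyl-1-hydroxy-7a-methyl-1,2,3,6,7,7a-hexahydro-5H-inden-5-one (C3 hydroxyl α, acetyl β) | CC(=O)[C@@]1(O)CCC2=CC(=O)CC[C@]12C | intermediate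
5 | (4S,5S)-4α-hydroxy-4β,5β-dimethyl-Δ9(10)-octalin-3,8-dione, i.e. (1S,8aS)-1-hydroxy-1,8a-dimethyl-1,3,4,7,8,8a-hexahydronaphthalene-2,6-dione | C[C@@]1(O)C(=O)CCC2=CC(=O)CC[C@]12C | intermediate
6 | (4R,5R)-4β,5β-dimethyl-Δ9(10)-octalin-3,8-dione, i.e. (1R,8aR)-1,8a-dimethyl-1,3,4,7,8,8a-hexahydronaphthalene-2,6-dione | C[C@H]1C(=O)CCC2=CC(=O)CC[C@]12C | intermediate
7 | (3S,4R,5R)-3β-hydroxy-4β,5β-dimethyl-Δ9(10)-octalin-8-one, i.e. (4aR,5R,6S)-6-hydroxy-4a,5-dimethyl-4,4a,5,6,7,8-hexahydronaphthalen-2(3H)-one | C[C@H]1[C@@H](O)CCC2=CC(=O)CC[C@]12C | intermediate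
8 | tiglic acid, (E)-2-methylbut-2-enoic acid | C/C=C(\C)C(=O)O | starting material
9 | (3R,4R,5R)-3α-tigloyloxy-4β,5β-dimethyl-Δ9(10)-octalin-8-one | C[C@H]1[C@H](OC(=O)/C(C)=C/C)CCC2=CC(=O)CC[C@]12C | intermediate
10 | 3α-tigloyloxy-8-(triethylsilyloxy)-4β,5β-dimethyl-10βH-Δ8(9)-octalin (cis-fused) | C[C@H]1[C@H](OC(=O)/C(C)=C/C)CC[C@@H]2C=C(O[Si](CC)(CC)CC)CC[C@]12C | intermediate
11 | 3α-tigloyloxy-9β-(triethylsilyloxy)-4β,5β-dimethyl-10βH-decalin-8-one | C[C@H]1[C@H](OC(=O)/C(C)=C/C)CC[C@@H]2[C@@H](O[Si](CC)(CC)CC)C(=O)CC[C@]12C | intermediate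
12 | (3R,4R,5R,9R,10S)-3α-tigloyloxy-9β-hydroxy-4β,5β-dimethyl-10βH-decalin-8-one | C[C@H]1[C@H](OC(=O)/C(C)=C/C)CC[C@@H]2[C@@H](O)C(=O)CC[C@]12C | intermediate
13 | 3-methylbut-2-enoic acid (senecioic acid) | CC(C)=CC(=O)O | starting material
14 | (3R,4R,5R,9R,10S)-3α-tigloyloxy-9β-senecioyloxy-4β,5β-dimethyl-10βH-decalin-8-one | C[C@H]1[C@H](OC(=O)/C(C)=C/C)CC[C@@H]2[C@@H](OC(=O)C=C(C)C)C(=O)CC[C@]12C | intermediate
15 | 2-bromopropene | CC(Br)=C | starting material
16 | lithium C7=C8 enolate of 14 | C[C@H]1[C@H](OC(=O)/C(C)=C/C)CC[C@@H]2[C@@H](OC(=O)C=C(C)C)C(O[Li])=CC[C@]12C | intermediate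
17 | chlorozinc C7=C8 enolate of 14 | C[C@H]1[C@H](OC(=O)/C(C)=C/C)CC[C@@H]2[C@@H](OC(=O)C=C(C)C)C(O[Zn]Cl)=CC[C@]12C | intermediate
18 | (3R,4R,5R,7R,9R,10S)-3α-tigloyloxy-9β-senecioyloxy-10βH-eremophil-11-en-8-one (7β-isopropenyl) | C=C(C)[C@H]1C[C@@]2(C)[C@H](CC[C@@H](OC(=O)/C(C)=C/C)[C@@H]2C)[C@@H](OC(=O)C=C(C)C)C1=O | target

Total step count: 10. Longest linear sequence: 10 steps (1 → 18).

Steps most likely to fail

1. Step 10. Enolisation may occur toward C9 instead of C7, the coupling may be slow on the crowded enolate, or the new double bond may migrate into conjugation with the ketone. The fallback changes the order of events and makes the C7–C11 bond by an aldol reaction while C9 is still a silyl ether; it sets out from 11 and returns at 18. Compound 11 is isolated (step 8 without the acid work-up), deprotonated at C7 with LiN(i-Pr)2 in THF at −78 °C and trapped with acetone to give the 7β-(2-hydroxypropan-2-yl) 9β-silyloxy ketone F1. Dehydration toward the methyl groups (SOCl2, pyridine, −20 °C, or Burgess reagent) should give the 7β-isopropenyl 9β-silyloxy ketone F2. HF·pyridine in THF frees the 7β-isopropenyl 9β-hydroxy ketone F3, and Steglich esterification with 13 (DCC, DMAP) gives 18.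

2. Step 6. E2 elimination of the activated axial alcohol (anti-periplanar axial hydrogens on C2 and C4) may outrun substitution at the hindered C3. The fallback sets C3 by an electron-transfer reduction and forms the ester with retention; it sets out from 6 and returns at 10. Compound 6 is first reductively silylated ([(Ph3P)CuH]6, Et3SiCl, toluene) to the cis-fused 8-silyloxy Δ8(9)-octalin-3-one F4. Reduction of the C3 ketone with SmI2/H2O/Et3N in THF should give the thermodynamically preferred equatorial 3α-alcohol F5. Yamaguchi esterification with 8 (2,4,6-trichlorobenzoyl chloride, Et3N, DMAP, toluene) then gives 10.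

3. Step 2. Over-oxidation (cleavage of the α-ketol) or competing attack on the enone alkene may erode the ketohydroxylation. The fallback separates hydroxylation and oxidation; it sets out from 3 and returns at 4. Dihydroxylation with catalytic OsO4 and N-methylmorpholine N-oxide in acetone/water, from the α face, gives the 3α,4-diol F6 without touching the enone. Parikh–Doering oxidation of the secondary alcohol (SO3·pyridine, DMSO, Et3N) gives 4.

Further compounds
F1 | step 10 | 3α-tigloyloxy-9β-(triethylsilyloxy)-7β-(2-hydroxypropan-2-yl)-4β,5β-dimethyl-10βH-decalin-8-one | C[C@H]1[C@H](OC(=O)/C(C)=C/C)CC[C@@H]2[C@@H](O[Si](CC)(CC)CC)C(=O)[C@@H](C(C)(C)O)C[C@]12C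
F2 | step 10 | 3α-tigloyloxy-9β-(triethylsilyloxy)-10βH-eremophil-11-en-8-one | C[C@H]1[C@H](OC(=O)/C(C)=C/C)CC[C@@H]2[C@@H](O[Si](CC)(CC)CC)C(=O)[C@@H](C(C)=C)C[C@]12C
F3 | step 10 | 3α-tigloyloxy-9β-hydroxy-10βH-eremophil-11-en-8-one | C[C@H]1[C@H](OC(=O)/C(C)=C/C)CC[C@@H]2[C@@H](O)C(=O)[C@@H](C(C)=C)C[C@]12C
F4 | step 6 | 8-(triethylsilyloxy)-4β,5β-dimethyl-10βH-Δ8(9)-octalin-3-one (cis-fused) | C[C@H]1C(=O)CC[C@@H]2C=C(O[Si](CC)(CC)CC)CC[C@]12C
F5 | step 6 | 3α-hydroxy-8-(triethylsilyloxy)-4β,5β-dimethyl-10βH-Δ8(9)-octalin (cis-fused) | C[C@H]1[C@H](O)CC[C@@H]2C=C(O[Si](CC)(CC)CC)CC[C@]12C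
F6 | step 2 | (1R,7aS)-1-hydroxy-1-[(1S)-1-hydroxyethyl]-7a-methyl-1,2,3,6,7,7a-hexahydro-5H-inden-5-one | C[C@H](O)[C@@]1(O)CCC2=CC(=O)CC[C@]12C
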